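**Assumption:** the SMILES is read as the I‑3→II‑8 linked biflavanone with configuration I‑(2S,3R), II‑(2R,3R). (+)‑Taxifolin, 2',4',6'‑trihydroxyacetophenone and boronic acid 8 are taken as commercial.

## Retrosynthetic overview

1. Target 10 ⇐ octabenzyl ether 9 by a single global hydrogenolysis.
2. 9 ⇐ 3‑aryl chromone 7 + arylboronic acid 8. The B‑ring of unit I goes on last, by a catalytic asymmetric conjugate arylation that dearomatises the γ‑pyrone ring and sets I‑C2 (catalyst) and I‑C3 (thermodynamic trans).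
3. 7 ⇐ 3‑iodochromone 6 + 8‑iodotaxifolin ether 3. The I‑3/II‑8 bond is made by borylation/Suzuki at the flat, non‑stereogenic chromone stage.
4. 6 ⇐ phloroacetophenone 4; 3 ⇐ (+)‑taxifolin 1, which supplies unit II with both rings and both stereocentres intact.
5. Ring order: unit II rings pre‑formed → chromone ring of unit I built (step 4) → dearomatised to the chroman‑4‑one (step 6).

## Route

**Step 1**
Reactants: 1, (+)‑taxifolin [(2R,3R)‑dihydroquercetin]
Product: 2, (2R,3R)‑5,7‑bis(benzyloxy)‑2‑[3,4‑bis(benzyloxy)phenyl]‑3‑hydroxychroman‑4‑one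
Conditions: BnBr (4.5 equiv), K2CO3, DMF, 50 °C, N2
Reagents that add atoms: benzyl bromide, BrCc1ccccc1 (four benzyl groups)
Why: Williamson etherification of the four phenols (the chelated 5‑OH needs the excess and warmth) while K2CO3 leaves the aliphatic 3‑OH free; capping the 4'‑ and 7‑phenols early shuts down quinone‑methide ring opening, so C2/C3 are retained.

**Step 2**
Reactants: 2, tetra‑O‑benzyltaxifolin
Product: 3, (2R,3R)‑5,7‑bis(benzyloxy)‑2‑[3,4‑bis(benzyloxy)phenyl]‑3‑hydroxy‑8‑iodochroman‑4‑one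
Conditions: NIS (1.05 equiv), TFA (cat.), MeCN/CH2Cl2, 0 °C → rt, dark
Reagents that add atoms: N‑iodosuccinimide, O=C1CCC(=O)N1I (iodine)
Why: Electrophilic aromatic iodination of the phloroglucinol‑type A ring goes to C8 because C6 is buttressed by two benzyloxy groups (the 5‑OBn is forced toward C6 by the peri carbonyl), as in per‑O‑alkylated 5,7‑dioxygenated flavonoids; the B ring is less nucleophilic and no stereocentre is touched.

**Step 3**
Reactants: 4, 2',4',6'‑trihydroxyacetophenone (phloroacetophenone)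
Product: 5, 1‑[2,4‑bis(benzyloxy)‑6‑hydroxyphenyl]ethanone
Conditions: BnBr (2.1 equiv), K2CO3, DMF, rt
Reagents that add atoms: benzyl bromide, BrCc1ccccc1 (two benzyl groups)
Why: Selective Williamson etherification; the 2‑OH hydrogen‑bonded to the acetyl carbonyl is the least nucleophilic and stays free for the ring closure.

**Step 4**
Reactants: 5, 2'‑hydroxy‑4',6'‑bis(benzyloxy)acetophenone
Product: 6, 5,7‑bis(benzyloxy)‑3‑iodo‑4H‑chromen‑4‑one
Conditions: DMF‑DMA, 95 °C; then I2, CHCl3, rt
Reagents that add atoms: N,N‑dimethylformamide dimethyl acetal, COC(OC)N(C)C (the C2–H carbon); iodine, II (iodine at C3)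
Why: Enaminone condensation followed by iodine‑triggered 6‑endo cyclisation with loss of Me2NH (Gammill 3‑iodochromone synthesis) builds the heteroaromatic γ‑pyrone ring of unit I with the C3 handle in place.

**Step 5**
Reactants: 3, 8‑iodo tetra‑O‑benzyltaxifolin; 6, 5,7‑bis(benzyloxy)‑3‑iodochromone
Product: 7, 5,7‑bis(benzyloxy)‑3‑{(2R,3R)‑5,7‑bis(benzyloxy)‑2‑[3,4‑bis(benzyloxy)phenyl]‑3‑hydroxy‑4‑oxochroman‑8‑yl}‑4H‑chromen‑4‑one
Conditions: 3, HBpin, Et3N, Pd(OAc)2/SPhos (cat.), dioxane, 80 °C; then 6, K3PO4 (aq), 60 °C, one pot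
Reagents that add atoms: none (boron and both iodines are lost)
Why: One‑pot Miyaura borylation/Suzuki–Miyaura coupling; SPhos tolerates the di‑ortho‑alkoxy aryl boronate, 3‑iodochromone coupling is the standard isoflavone construction, and the free 3‑OH, ketone and both stereocentres of unit II are spectators.

**Step 6 (key step)**
Reactants: 7, 3‑aryl chromone; 8, [3,4‑bis(benzyloxy)phenyl]boronic acid
Product: 9, (2S,3R)‑5,7‑bis(benzyloxy)‑2‑[3,4‑bis(benzyloxy)phenyl]‑3‑{(2R,3R)‑5,7‑bis(benzyloxy)‑2‑[3,4‑bis(benzyloxy)phenyl]‑3‑hydroxy‑4‑oxochroman‑8‑yl}chroman‑4‑one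
Conditions: 8 (3 equiv), Pd(TFA)2 (10 mol%), (R)‑t‑BuPyOx (12 mol%), NH4PF6, H2O, ClCH2CH2Cl, 60 °C, N2; then TsOH (cat.), CHCl3, rt to equilibrate C3
Reagents that add atoms: boronic acid 8, OB(O)c1ccc(OCc2ccccc2)c(OCc2ccccc2)c1 (aryl group at C2; the C3 hydrogen comes from water)
Why: Proposed new method: a cationic aryl–Pd(II)/PyOx species should carbopalladate the chromone C2=C3 bond with aryl going to the unsubstituted, oxygen‑bearing C2 and Pd to C3 (an oxa‑π‑allyl stabilised by carbonyl and aryl), and protonolysis then gives the chroman‑4‑one, so the pyrone is dearomatised; the ligand sets C2 as S (the R ligand is chosen by analogy with simple chromones; its antipode is used if the sense is reversed), and the acidic, doubly activated C3–H equilibrates under acid to the diequatorial 2,3‑trans (3R) isomer without opening the ring; the closest known reaction is Pd/PyOx‑ or Rh‑catalysed asymmetric conjugate addition of arylboronic acids to 3‑unsubstituted chromones giving flavanones, here extended to a 3‑aryl (isoflavone‑type) chromone.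

**Step 7**
Reactants: 9, octa‑O‑benzyl biflavanone
Product: 10, (2S,3R)‑2‑(3,4‑dihydroxyphenyl)‑3‑[(2R,3R)‑2‑(3,4‑dihydroxyphenyl)‑3,5,7‑trihydroxy‑4‑oxochroman‑8‑yl]‑5,7‑dihydroxychroman‑4‑one (target)
Conditions: H2 (1 atm), Pd(OH)2/C, THF/MeOH, rt
Reagents that add atoms: none (hydrogen only)
Why: Neutral hydrogenolysis cleaves all eight aryl benzyl ethers, while the chelated aryl ketones and the four stereocentres are unaffected under these non‑basic, non‑acidic conditions.

## Compound list

1 | (+)‑taxifolin, (2R,3R) | O=C1c2c(O)cc(O)cc2O[C@H](c2ccc(O)c(O)c2)[C@H]1O | starting material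
2 | 5,7,3',4'‑tetra‑O‑benzyl‑(2R,3R)‑taxifolin | O=C1c2c(OCc3ccccc3)cc(OCc3ccccc3)cc2O[C@H](c2ccc(OCc3ccccc3)c(OCc3ccccc3)c2)[C@H]1O | intermediate
3 | 8‑iodo‑5,7,3',4'‑tetra‑O‑benzyl‑(2R,3R)‑taxifolin | O=C1c2c(OCc3ccccc3)cc(OCc3ccccc3)c(I)c2O[C@H](c2ccc(OCc3ccccc3)c(OCc3ccccc3)c2)[C@H]1O | intermediate
4 | 2',4',6'‑trihydroxyacetophenone | CC(=O)c1c(O)cc(O)cc1O | starting material
5 | 1‑[2,4‑bis(benzyloxy)‑6‑hydroxyphenyl]ethanone | CC(=O)c1c(O)cc(OCc2ccccc2)cc1OCc1ccccc1 | intermediate
6 | 5,7‑bis(benzyloxy)‑3‑iodo‑4H‑chromen‑4‑one | O=c1c(I)coc2cc(OCc3ccccc3)cc(OCc3ccccc3)c12 | intermediate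
7 | 3‑(taxifolin‑8‑yl)chromone, hexabenzyl ether, (2R,3R) in unit II | O=c1c(-c2c(OCc3ccccc3)cc(OCc3ccccc3)c3c2O[C@H](c2ccc(OCc4ccccc4)c(OCc4ccccc4)c2)[C@@H](O)C3=O)coc2cc(OCc3ccccc3)cc(OCc3ccccc3)c12 | intermediate
8 | [3,4‑bis(benzyloxy)phenyl]boronic acid | OB(O)c1ccc(OCc2ccccc2)c(OCc2ccccc2)c1 | starting material
9 | octa‑O‑benzyl biflavanone, I‑(2S,3R), II‑(2R,3R) | O=C1c2c(OCc3ccccc3)cc(OCc3ccccc3)cc2O[C@H](c2ccc(OCc3ccccc3)c(OCc3ccccc3)c2)[C@H]1c1c(OCc2ccccc2)cc(OCc2ccccc2)c2c1O[C@H](c1ccc(OCc3ccccc3)c(OCc3ccccc3)c1)[C@@H](O)C2=O | intermediate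
10 | target biflavanone, I‑(2S,3R), II‑(2R,3R) | O=C1c2c(O)cc(O)cc2O[C@H](c2ccc(O)c(O)c2)[C@H]1c1c(O)cc(O)c2c1O[C@H](c1ccc(O)c(O)c1)[C@@H](O)C2=O | target

## Summary

Total steps: 7. Longest linear sequence: 5 (steps 1, 2, 5, 6, 7; the chromone branch, steps 3, 4, 5, 6, 7, is also 5).

Steps most likely to fail, each with a fallback that changes the approach:

1. **Step 6** (asymmetric dearomative arylation of the hindered 3‑aryl chromone). Fallback: give up catalyst control and activate 7 as its 4‑silyloxybenzopyrylium triflate (TBSOTf), add the 3,4‑bis(benzyloxy)phenyl group as an arylcopper/zinc reagent, hydrolyse the silyl enol ether, equilibrate C3 to trans and separate the two C2 epimers; these are diastereomers because unit II is enantiopure.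
2. **Step 5** (hindered Suzuki with a protodeboronation‑prone 2,6‑dialkoxyaryl boronate; the protodeboronated by‑product is 2 and can be recycled). Fallback: reverse the polarity by inserting zinc (Zn, LiCl) into the C–I bond of 6 and Negishi‑coupling the resulting 3‑chromonylzinc iodide with aryl iodide 3, so no aryl boronate is needed.
3. **Step 2** (C8 versus C6 or B‑ring iodination). Fallback: fix the regiochemistry by construction instead of substitution: iodinate ketone 5 ortho to its free OH (the future C8), condense with 3,4‑bis(benzyloxy)benzaldehyde to the chalcone, then asymmetric epoxidation (Juliá–Colonna) and cyclisation to the same 8‑iodo dihydroflavonol 3.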